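**Retrosynthetic overview** (numbering of the tricyclo[5.4.0.0^2,8]undecane core: C9 = ketone carbon, C2 = quaternary cyclobutane carbon, C6 = CMe2, C7 = cyclobutane CH)
1. Target 27 ⇐ stepwise acylation of O4 (angelate) and O3 ((R)-2-methylbutanoate) of a 3,4-cis-diol ⇐ osmylation of the C3=C4 olefin of tricyclic dienone 21, anti to the 5-silyloxy group.
2. Key disconnection C6–C7: the seven-membered ring C1–C2–C3–C4–C5–C6–C7 is closed last, by iron-hydride hydrogen-atom transfer to an isopropenyl group and 7-exo addition of the resulting C6 radical to the C7 tosylhydrazone of bicycle 18, followed by loss of sulfinate and N2 to leave C7–H.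
3. Enabling feature: C2 and C7 are the two one-carbon bridges of the bicyclo[3.1.1]heptenone and lie 1,3 across the cyclobutane C1–C2–C8–C7; the (Z)-alkenyl arm on quaternary C2 is pseudo-axial, anti to the C9–C10–C11 bridge, and therefore hangs directly under C7.
4. The four- and six-membered rings form together (step 8) by intramolecular [2+2] cycloaddition of a vinylketene from dienynoic acid 10; a temporary silyloxy stereocentre at the future C9 carbonyl relays the absolute configuration and is later oxidised away.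
5. Acid 10 ⇐ (E)-3-methylpent-2-en-4-yn-1-ol (C9, C8, C2 + Me, C3, C4), methyl 3-methylbut-2-enoate (C7, C1, C11 + Me, C10) and methacrolein (C5, C6 + 2 Me), joined by a catalytic asymmetric vinylogous aldol and a catalytic asymmetric alkynylation. Ring order: cyclobutane + cyclohexene (step 8), then cycloheptane (step 13).

Key step: step 13

Assumption: 3, 23 and 25 are bought isomerically pure, and the catalyst enantiomers in steps 3 and 5 are specified by the aldehyde face they must expose, because the sense of induction of each ligand would have to be confirmed on these substrates.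

**Step 1**
Reactants: 1 methyl 3-methylbut-2-enoate
Product: 2 tert-butyl[(1-methoxy-3-methylbuta-1,3-dien-1-yl)oxy]dimethylsilane
Conditions: LDA, THF, −78 °C; DMPU, TBSCl, −78 °C → rt
Reagents that add atoms: tert-butyldimethylsilyl chloride CC(C)(C)[Si](C)(C)Cl
Why: γ-deprotonation of the senecioate gives the extended ester dienolate, which is O-silylated (silyl ketene acetal formation) to the silyl dienol ether; no stereocentre is formed.

**Step 2**
Reactants: 3 (2E)-3-methylpent-2-en-4-yn-1-ol
Product: 4 (2E)-3-methylpent-2-en-4-ynal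
Conditions: activated MnO2, CH2Cl2, rt
Reagents that add atoms: none
Why: MnO2 oxidation of a primary allylic alcohol should give the enynal without touching the alkyne or the (E)-olefin geometry.

**Step 3**
Reactants: 4 (2E)-3-methylpent-2-en-4-ynal; 2 silyl dienol ether
Product: 5 methyl (2E,5S,6E)-5-hydroxy-3,7-dimethylnona-2,6-dien-8-ynoate
Conditions: SiCl4 (1.1 equiv), chiral bisphosphoramide (5 mol%, enantiomer that exposes the Si face of the aldehyde), i-Pr2NEt (10 mol%), CH2Cl2, −78 °C; aqueous work-up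
Reagents that add atoms: none
Why: Lewis-base-activated SiCl4 vinylogous Mukaiyama aldol: the dienol ether reacts at its γ-carbon with the aldehyde bound to the chiral phosphoramide–trichlorosilyl cation, and attack on the Si face sets C5 as S.

**Step 4**
Reactants: 5 methyl (2E,5S,6E)-5-hydroxy-3,7-dimethylnona-2,6-dien-8-ynoate
Product: 6 methyl (2E,5S,6E)-3,7-dimethyl-5-[(triethylsilyl)oxy]nona-2,6-dien-8-ynoate
Conditions: TESCl, imidazole, DMF, 0 °C
Reagents that add atoms: triethylsilyl chloride CC[Si](Cl)(CC)CC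
Why: Standard silyl ether formation on the secondary allylic alcohol; the stereocentre is not touched.

**Step 5**
Reactants: 6 methyl (2E,5S,6E)-3,7-dimethyl-5-[(triethylsilyl)oxy]nona-2,6-dien-8-ynoate; 7 2-methylprop-2-enal (methacrolein)
Product: 8 methyl (2E,5S,6E,10S)-10-hydroxy-3,7,11-trimethyl-5-[(triethylsilyl)oxy]dodeca-2,6,11-trien-8-ynoate
Conditions: Me2Zn (3 equiv), ProPhenol ligand (20 mol%, enantiomer that delivers the alkynyl group to the Re face of the aldehyde), Ph3P=O (40 mol%), toluene, 4 °C; water quench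
Reagents that add atoms: none
Why: Zn–ProPhenol asymmetric alkynylation of an enal: the dinuclear zinc complex binds the aldehyde and the zinc acetylide, and Re-face delivery sets C10 as S under catalyst control, the remote C5 centre having no influence.

**Step 6**
Reactants: 8 methyl (2E,5S,6E,10S)-10-hydroxy-3,7,11-trimethyl-5-[(triethylsilyl)oxy]dodeca-2,6,11-trien-8-ynoate
Product: 9 methyl (2E,5S,6E,10S)-10-[(tert-butyldimethylsilyl)oxy]-3,7,11-trimethyl-5-[(triethylsilyl)oxy]dodeca-2,6,11-trien-8-ynoate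
Conditions: TBSOTf, 2,6-lutidine, CH2Cl2, −78 °C
Reagents that add atoms: tert-butyldimethylsilyl trifluoromethanesulfonate CC(C)(C)[Si](C)(C)OS(=O)(=O)C(F)(F)F
Why: Silylation of the hindered propargylic alcohol with the silyl triflate; a silyl ether is chosen because it offers no activated C–H bond for 1,5-hydrogen transfer to the radical of step 13.

**Step 7**
Reactants: 9 methyl (2E,5S,6E,10S)-10-[(tert-butyldimethylsilyl)oxy]-3,7,11-trimethyl-5-[(triethylsilyl)oxy]dodeca-2,6,11-trien-8-ynoate
Product: 10 (2E,5S,6E,10S)-10-[(tert-butyldimethylsilyl)oxy]-3,7,11-trimethyl-5-[(triethylsilyl)oxy]dodeca-2,6,11-trien-8-ynoic acid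
Conditions: LiOH·H2O, THF/MeOH/H2O, rt; then 1 M HCl to pH 4, 0 °C
Reagents that add atoms: lithium hydroxide [Li+].[OH-]
Why: Saponification of the methyl ester; the two silyl ethers and the enyne should survive aqueous LiOH at room temperature.

**Step 8**
Reactants: 10 (2E,5S,6E,10S)-10-[(tert-butyldimethylsilyl)oxy]-3,7,11-trimethyl-5-[(triethylsilyl)oxy]dodeca-2,6,11-trien-8-ynoic acid
Product: 13 (1R,4S,5R,7R)-7-[(3S)-3-[(tert-butyldimethylsilyl)oxy]-4-methylpent-4-en-1-yn-1-yl]-7-methyl-2-methylidene-4-[(triethylsilyl)oxy]bicyclo[3.1.1]heptan-6-one, via acid chloride 11 (not isolated), via vinylketene 12 (not isolated)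
Conditions: 1-chloro-N,N,2-trimethylprop-1-en-1-amine, CH2Cl2, 0 °C; then slow addition to Et3N, toluene, 110 °C (0.005 M)
Reagents that add atoms: none
Why: Intramolecular ketene–olefin [2+2] cycloaddition of the vinylketene formed by 1,4-dehydrochlorination: the ketene carbonyl carbon bonds to C6 and the ketene α-carbon to C7 (tertiary and propargylic, best able to carry positive charge), which gives the bridged bicyclo[3.1.1]heptan-6-one; addition is suprafacial on the (E)-olefin, so the methyl group ends syn and the alkynyl group anti to the three-carbon bridge, and because the tether must attack from one face while the C5 silyloxy group takes the in-plane position remote from the cis-methyl group (allylic strain), the (5S) centre fixes all four ring stereocentres.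

**Step 9**
Reactants: 13 (1R,4S,5R,7R)-7-[(3S)-3-[(tert-butyldimethylsilyl)oxy]-4-methylpent-4-en-1-yn-1-yl]-7-methyl-2-methylidene-4-[(triethylsilyl)oxy]bicyclo[3.1.1]heptan-6-one
Product: 14 (1R,2S,5R,7R)-7-[(3S)-3-[(tert-butyldimethylsilyl)oxy]-4-methylpent-4-en-1-yn-1-yl]-2-hydroxy-7-methyl-4-methylidenebicyclo[3.1.1]heptan-6-one
Conditions: PPTS, MeOH/CH2Cl2, 0 °C
Reagents that add atoms: none
Why: Acid-catalysed methanolysis removes the more labile triethylsilyl ether, while the tert-butyldimethylsilyl ether reacts much more slowly and should remain.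

**Step 10**
Reactants: 14 (1R,2S,5R,7R)-7-[(3S)-3-[(tert-butyldimethylsilyl)oxy]-4-methylpent-4-en-1-yn-1-yl]-2-hydroxy-7-methyl-4-methylidenebicyclo[3.1.1]heptan-6-one
Product: 16 (1R,5R,7R)-7-[(3S)-3-[(tert-butyldimethylsilyl)oxy]-4-methylpent-4-en-1-yn-1-yl]-4,7-dimethylbicyclo[3.1.1]hept-3-ene-2,6-dione, via β,γ-unsaturated dione 15 (not isolated)
Conditions: Dess–Martin periodinane, CH2Cl2, 0 °C → rt; then DBU (0.2 equiv), rt
Reagents that add atoms: none
Why: Dess–Martin oxidation erases the relay stereocentre, and DBU isomerises the β,γ-unsaturated ketone through its dienolate to the conjugated trisubstituted enone; the bridgehead C–H bonds cannot enolise (Bredt's rule), so no stereocentre is at risk.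

**Step 11**
Reactants: 16 (1R,5R,7R)-7-[(3S)-3-[(tert-butyldimethylsilyl)oxy]-4-methylpent-4-en-1-yn-1-yl]-4,7-dimethylbicyclo[3.1.1]hept-3-ene-2,6-dione
Product: 17 (1R,5R,7R)-7-[(1Z,3R)-3-[(tert-butyldimethylsilyl)oxy]-4-methylpenta-1,4-dien-1-yl]-4,7-dimethylbicyclo[3.1.1]hept-3-ene-2,6-dione
Conditions: H2 (1 atm), Lindlar catalyst, quinoline, EtOAc, rt
Reagents that add atoms: none
Why: Lindlar semihydrogenation adds H2 syn to the alkyne and gives the (Z)-olefin needed for ring closure, while the poisoned catalyst should leave the enone and the 1,1-disubstituted olefin untouched.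

**Step 12**
Reactants: 17 (1R,5R,7R)-7-[(1Z,3R)-3-[(tert-butyldimethylsilyl)oxy]-4-methylpenta-1,4-dien-1-yl]-4,7-dimethylbicyclo[3.1.1]hept-3-ene-2,6-dione
Product: 18 6-(tosylhydrazone) of 17: N′-[7-[(1Z,3R)-3-[(tert-butyldimethylsilyl)oxy]-4-methylpenta-1,4-dien-1-yl]-4,7-dimethyl-2-oxobicyclo[3.1.1]hept-3-en-6-ylidene]-4-methylbenzenesulfonohydrazide
Conditions: TsNHNH2 (1.05 equiv), PPTS (cat.), THF, 4 Å MS, rt
Reagents that add atoms: p-toluenesulfonyl hydrazide Cc1ccc(cc1)S(=O)(=O)NN
Why: Hydrazone condensation: the strained, non-conjugated cyclobutanone carbonyl is much more electrophilic than the conjugated enone carbonyl, so one equivalent of hydrazide under mild acid catalysis in a non-nucleophilic solvent should react at C6 only.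

**Step 13**
Reactants: 18 6-(tosylhydrazone) of 17
Product: 21 (1R,2R,5R,7S,8R)-5-[(tert-butyldimethylsilyl)oxy]-2,6,6,11-tetramethyltricyclo[5.4.0.0^2,8]undeca-3,10-dien-9-one, via cyclised tosylhydrazine 19 (not isolated), via monoalkyl diazene 20 (not isolated)
Conditions: Fe(acac)3 (30 mol%), PhSiH3 (3 equiv), EtOH (0.01 M), 60 °C; then NaOAc (5 equiv), 80 °C
Reagents that add atoms: none
Why: Proposed new method: an iron hydride formed from Fe(acac)3 and PhSiH3 transfers a hydrogen atom to the CH2 terminus of the isopropenyl group (creating the second methyl group on C6), the tertiary C6 radical adds 7-exo-trig to the carbon of the C7 sulfonylhydrazone, the hydrazinyl radical is reduced to 19, and warming with acetate expels p-toluenesulfinate to give diazene 20, which loses N2 and leaves C7–H. The closest known reactions are the iron-catalysed reductive coupling of olefins with sulfonylhydrazones (olefin hydromethylation), hydrogen-atom-transfer-initiated cyclisations of alkene-tethered ketone tosylhydrazones to five- and six-membered rings, and the base-induced collapse of N-alkyl-N′-tosylhydrazines to alkanes known from tosylhydrazone reductions; new here are the seven-membered ring, the cyclobutanone-derived acceptor and the one-pot denitrogenation at a fully substituted carbon. One ring is closed, the cycloheptene, through the C6–C7 bond in the 7-exo mode onto C=N, and this is favoured because C2 and C7 are held 1,3 on the rigid cyclobutane and the (Z)-olefin removes further rotors, so the radical sits beneath the hydrazone carbon. C7 is the only new stereocentre: the arm can reach C7 only from the face anti to the C9–C11 bridge, and hydrogen then replaces nitrogen on the remaining open face. C6 becomes the non-stereogenic gem-dimethyl carbon, and the C5 centre is untouched. The step needs chemoselective hydrogen-atom transfer to the 1,1-disubstituted olefin, which the substrate secures because its other olefins are a 1,2-disubstituted alkene and a β,β-disubstituted enone (both poor acceptors under these conditions), and it needs an adduct radical that does not open the cyclobutane, which a nitrogen-centred radical (unlike the alkoxyl radical from the free ketone) provides.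

**Step 14**
Reactants: 21 (1R,2R,5R,7S,8R)-5-[(tert-butyldimethylsilyl)oxy]-2,6,6,11-tetramethyltricyclo[5.4.0.0^2,8]undeca-3,10-dien-9-one
Product: 22 (1R,2R,3S,4S,5S,7S,8R)-5-[(tert-butyldimethylsilyl)oxy]-3,4-dihydroxy-2,6,6,11-tetramethyltricyclo[5.4.0.0^2,8]undec-10-en-9-one
Conditions: OsO4 (5 mol%), NMO, acetone/H2O, rt
Reagents that add atoms: N-methylmorpholine N-oxide C[N+]1([O-])CCOCC1; water O (both oxygens delivered through catalytic osmium tetroxide O=[Os](=O)(=O)=O)
Why: Catalytic osmylation (Upjohn dihydroxylation) of the electron-richer cis-disubstituted olefin rather than the enone; syn addition from the face anti to the allylic 5-silyloxy group sets C3 and C4 cis to each other and trans to O5.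

**Step 15**
Reactants: 22 (1R,2R,3S,4S,5S,7S,8R)-5-[(tert-butyldimethylsilyl)oxy]-3,4-dihydroxy-2,6,6,11-tetramethyltricyclo[5.4.0.0^2,8]undec-10-en-9-one; 23 (2Z)-2-methylbut-2-enoic anhydride (angelic anhydride)
Product: 24 (1R,2R,3S,4S,5S,7S,8R)-5-[(tert-butyldimethylsilyl)oxy]-3-hydroxy-2,6,6,11-tetramethyl-9-oxotricyclo[5.4.0.0^2,8]undec-10-en-4-yl (2Z)-2-methylbut-2-enoate
Conditions: LiHMDS (1.0 equiv), THF, −78 °C; then 23 (1.1 equiv), −78 → −40 °C; AcOH quench
Reagents that add atoms: none
Why: Kinetic acylation of a lithium alkoxide by the anhydride: the 3-hydroxyl is neopentylic (next to quaternary C2) and the 4-hydroxyl is not, so O4 should react first, and the low temperature without a nucleophilic catalyst avoids angelate-to-tiglate isomerisation and acyl migration, O–H deprotonation being faster than enolisation of the enone, whose α′-position is a bridgehead.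

**Step 16**
Reactants: 24 the 4-O-angelate; 25 (2R)-2-methylbutanoic acid
Product: 26 (1R,2R,3S,4S,5S,7S,8R)-5-[(tert-butyldimethylsilyl)oxy]-2,6,6,11-tetramethyl-3-{[(2R)-2-methylbutanoyl]oxy}-9-oxotricyclo[5.4.0.0^2,8]undec-10-en-4-yl (2Z)-2-methylbut-2-enoate
Conditions: EDC·HCl, DMAP, CH2Cl2, rt → 35 °C
Reagents that add atoms: none
Why: Steglich-type carbodiimide esterification of the only free hydroxyl; these conditions should not enolise the α-stereocentre of 25.

**Step 17**
Reactants: 26 the diester silyl ether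
Product: 27 (1R,2R,3S,4R,5S,7S,8R)-5-hydroxy-2,6,6,11-tetramethyl-3-{[(2R)-2-methylbutanoyl]oxy}-9-oxotricyclo[5.4.0.0^2,8]undec-10-en-4-yl (2Z)-2-methylbut-2-enoate (target)
Conditions: HF·pyridine, pyridine/THF, 0 °C → rt
Reagents that add atoms: none
Why: Fluoride cleavage of the Si–O bond under buffered, weakly acidic conditions, which should spare both esters, the angelate geometry and the enone and avoid acyl migration.

**Compound list**
1 | methyl 3-methylbut-2-enoate | COC(=O)C=C(C)C | starting material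
2 | tert-butyl[(1-methoxy-3-methylbuta-1,3-dien-1-yl)oxy]dimethylsilane (ketene acetal geometry not defined) | C=C(C)C=C(OC)O[Si](C)(C)C(C)(C)C | intermediate
3 | (2E)-3-methylpent-2-en-4-yn-1-ol | OC/C=C(\C)C#C | starting material
4 | (2E)-3-methylpent-2-en-4-ynal | O=C/C=C(\C)C#C | intermediate
5 | methyl (2E,5S,6E)-5-hydroxy-3,7-dimethylnona-2,6-dien-8-ynoate | COC(=O)/C=C(\C)C[C@H](O)/C=C(\C)C#C | intermediate
6 | methyl (2E,5S,6E)-3,7-dimethyl-5-[(triethylsilyl)oxy]nona-2,6-dien-8-ynoate | COC(=O)/C=C(\C)C[C@H](O[Si](CC)(CC)CC)/C=C(\C)C#C | intermediate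
7 | 2-methylprop-2-enal (methacrolein) | CC(=C)C=O | starting material
8 | methyl (2E,5S,6E,10S)-10-hydroxy-3,7,11-trimethyl-5-[(triethylsilyl)oxy]dodeca-2,6,11-trien-8-ynoate | COC(=O)/C=C(\C)C[C@H](O[Si](CC)(CC)CC)/C=C(\C)C#C[C@@H](O)C(C)=C | intermediate
9 | methyl (2E,5S,6E,10S)-10-[(tert-butyldimethylsilyl)oxy]-3,7,11-trimethyl-5-[(triethylsilyl)oxy]dodeca-2,6,11-trien-8-ynoate | COC(=O)/C=C(\C)C[C@H](O[Si](CC)(CC)CC)/C=C(\C)C#C[C@@H](O[Si](C)(C)C(C)(C)C)C(C)=C | intermediate
10 | (2E,5S,6E,10S)-10-[(tert-butyldimethylsilyl)oxy]-3,7,11-trimethyl-5-[(triethylsilyl)oxy]dodeca-2,6,11-trien-8-ynoic acid | OC(=O)/C=C(\C)C[C@H](O[Si](CC)(CC)CC)/C=C(\C)C#C[C@@H](O[Si](C)(C)C(C)(C)C)C(C)=C | intermediate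
11 | acid chloride of 10 (not isolated) | ClC(=O)/C=C(\C)C[C@H](O[Si](CC)(CC)CC)/C=C(\C)C#C[C@@H](O[Si](C)(C)C(C)(C)C)C(C)=C | intermediate
12 | (5S,6E,10S)-10-[(tert-butyldimethylsilyl)oxy]-7,11-dimethyl-3-methylidene-5-[(triethylsilyl)oxy]dodeca-1,6,11-trien-8-yn-1-one, the vinylketene (not isolated) | O=C=CC(=C)C[C@H](O[Si](CC)(CC)CC)/C=C(\C)C#C[C@@H](O[Si](C)(C)C(C)(C)C)C(C)=C | intermediate
13 | (1R,4S,5R,7R)-7-[(3S)-3-[(tert-butyldimethylsilyl)oxy]-4-methylpent-4-en-1-yn-1-yl]-7-methyl-2-methylidene-4-[(triethylsilyl)oxy]bicyclo[3.1.1]heptan-6-one (4-silyloxy syn to the C6 carbonyl bridge; 7-methyl syn and 7-alkynyl anti to the C2–C4 bridge) | O=C1[C@H]2[C@@H](O[Si](CC)(CC)CC)CC(=C)[C@@H]1[C@@]2(C)C#C[C@@H](O[Si](C)(C)C(C)(C)C)C(C)=C | intermediate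
14 | (1R,2S,5R,7R)-7-[(3S)-3-[(tert-butyldimethylsilyl)oxy]-4-methylpent-4-en-1-yn-1-yl]-2-hydroxy-7-methyl-4-methylidenebicyclo[3.1.1]heptan-6-one | O=C1[C@H]2[C@@H](O)CC(=C)[C@@H]1[C@@]2(C)C#C[C@@H](O[Si](C)(C)C(C)(C)C)C(C)=C | intermediate
15 | (1R,5R,7R)-7-[(3S)-3-[(tert-butyldimethylsilyl)oxy]-4-methylpent-4-en-1-yn-1-yl]-7-methyl-4-methylidenebicyclo[3.1.1]heptane-2,6-dione (not isolated) | O=C1[C@H]2C(=O)CC(=C)[C@@H]1[C@@]2(C)C#C[C@@H](O[Si](C)(C)C(C)(C)C)C(C)=C | intermediate
16 | (1R,5R,7R)-7-[(3S)-3-[(tert-butyldimethylsilyl)oxy]-4-methylpent-4-en-1-yn-1-yl]-4,7-dimethylbicyclo[3.1.1]hept-3-ene-2,6-dione | O=C1[C@H]2C(=O)C=C(C)[C@@H]1[C@@]2(C)C#C[C@@H](O[Si](C)(C)C(C)(C)C)C(C)=C | intermediate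
17 | (1R,5R,7R)-7-[(1Z,3R)-3-[(tert-butyldimethylsilyl)oxy]-4-methylpenta-1,4-dien-1-yl]-4,7-dimethylbicyclo[3.1.1]hept-3-ene-2,6-dione | O=C1[C@H]2C(=O)C=C(C)[C@@H]1[C@@]2(C)/C=C\[C@@H](O[Si](C)(C)C(C)(C)C)C(C)=C | intermediate
18 | 6-(tosylhydrazone) of 17 (C=N geometry not defined; core and side-chain configuration as in 17) | Cc1ccc(cc1)S(=O)(=O)NN=C1[C@H]2C(=O)C=C(C)[C@@H]1[C@@]2(C)/C=C\[C@@H](O[Si](C)(C)C(C)(C)C)C(C)=C | intermediate
19 | N′-[5-[(tert-butyldimethylsilyl)oxy]-2,6,6,11-tetramethyl-9-oxotricyclo[5.4.0.0^2,8]undeca-3,10-dien-7-yl]-4-methylbenzenesulfonohydrazide, ring configuration as in 21 with N on C7 in place of H (not isolated) | C1=C[C@@]2(C)[C@@H]3C(=O)C=C(C)[C@H]2[C@]3(NNS(=O)(=O)c2ccc(C)cc2)C(C)(C)[C@@H]1O[Si](C)(C)C(C)(C)C | intermediate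
20 | 7-diazenyl analogue of 21 (monoalkyl diazene, not isolated) | C1=C[C@@]2(C)[C@@H]3C(=O)C=C(C)[C@H]2[C@]3(N=N)C(C)(C)[C@@H]1O[Si](C)(C)C(C)(C)C | intermediate
21 | (1R,2R,5R,7S,8R)-5-[(tert-butyldimethylsilyl)oxy]-2,6,6,11-tetramethyltricyclo[5.4.0.0^2,8]undeca-3,10-dien-9-one | C1=C[C@@]2(C)[C@@H]3C(=O)C=C(C)[C@H]2[C@@H]3C(C)(C)[C@@H]1O[Si](C)(C)C(C)(C)C | intermediate
22 | (1R,2R,3S,4S,5S,7S,8R)-5-[(tert-butyldimethylsilyl)oxy]-3,4-dihydroxy-2,6,6,11-tetramethyltricyclo[5.4.0.0^2,8]undec-10-en-9-one (3,4-diol cis, both trans to O5) | O[C@@H]1[C@@H](O[Si](C)(C)C(C)(C)C)C(C)(C)[C@@H]2[C@H]3C(=O)C=C(C)[C@@H]2[C@@]3(C)[C@@H]1O | intermediate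
23 | (2Z)-2-methylbut-2-enoic anhydride (angelic anhydride) | C/C=C(/C)C(=O)OC(=O)C(/C)=C\C | starting material
24 | (1R,2R,3S,4S,5S,7S,8R)-5-[(tert-butyldimethylsilyl)oxy]-3-hydroxy-2,6,6,11-tetramethyl-9-oxotricyclo[5.4.0.0^2,8]undec-10-en-4-yl (2Z)-2-methylbut-2-enoate | C/C=C(/C)C(=O)O[C@@H]1[C@@H](O[Si](C)(C)C(C)(C)C)C(C)(C)[C@@H]2[C@H]3C(=O)C=C(C)[C@@H]2[C@@]3(C)[C@@H]1O | intermediate
25 | (2R)-2-methylbutanoic acid | CC[C@@H](C)C(=O)O | starting material
26 | (1R,2R,3S,4S,5S,7S,8R)-5-[(tert-butyldimethylsilyl)oxy]-2,6,6,11-tetramethyl-3-{[(2R)-2-methylbutanoyl]oxy}-9-oxotricyclo[5.4.0.0^2,8]undec-10-en-4-yl (2Z)-2-methylbut-2-enoate | C/C=C(/C)C(=O)O[C@@H]1[C@@H](O[Si](C)(C)C(C)(C)C)C(C)(C)[C@@H]2[C@H]3C(=O)C=C(C)[C@@H]2[C@@]3(C)[C@@H]1OC(=O)[C@H](C)CC | intermediate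
27 | (1R,2R,3S,4R,5S,7S,8R)-5-hydroxy-2,6,6,11-tetramethyl-3-{[(2R)-2-methylbutanoyl]oxy}-9-oxotricyclo[5.4.0.0^2,8]undec-10-en-4-yl (2Z)-2-methylbut-2-enoate | C/C=C(/C)C(=O)O[C@@H]1[C@@H](O)C(C)(C)[C@@H]2[C@H]3C(=O)C=C(C)[C@@H]2[C@@]3(C)[C@@H]1OC(=O)[C@H](C)CC | target

**Step count and risks**
Total: 17 steps. Longest linear sequence: 16 steps (3 → 27, steps 2–17); step 1 is a one-step branch.

Steps most likely to fail:

Step 13 (proposed new method). The tertiary radical may be reduced to an isopropyl group before it cyclises, or the cyclised sulfonylhydrazine may not collapse cleanly to the C–H compound. The fallback uses known chemistry and sets out from ketone 17. Cobalt-catalysed Markovnikov hydrochlorination of the isopropenyl group (Co(salen)-type catalyst, TsCl, PhSiH3, EtOH) would give the tertiary chloride F1. Condensation with 1-amino-2-phenylaziridine at the cyclobutanone would give the N-aziridinylimine F2. Slow addition of Bu3SnH/AIBN in refluxing benzene would then run an N-aziridinylimine radical cyclisation: chlorine abstraction, 7-exo addition of the tertiary radical to C=N, loss of styrene and N2 from the aminyl radical, and hydrogen transfer to the C7 radical. This returns to the route at 21.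

Step 8. The ketene may dimerise or oligomerise, proton loss may occur at C4 instead of the methyl group (both regiochemical outcomes converge at 16), or facial control by the silyloxy centre may be incomplete. The fallback sets out from acid 10: coupling with pyrrolidine (EDC, HOBt) would give the pyrrolidine amide F3. Treatment with Tf2O and 2,4,6-collidine in 1,2-dichloroethane at reflux would generate the vinylketeniminium salt, a more electrophilic partner that undergoes the same intramolecular [2+2] cycloaddition. Aqueous hydrolysis of the cyclobutaniminium salt comes back to the route at 13.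

Step 15. Acylation may occur at the neopentylic 3-hydroxyl, or the acyl group may migrate between the cis oxygens under basic conditions. The fallback sets out from diol 22: kinetic silylation of the 4-hydroxyl (TESCl, imidazole, −40 °C) would give the 4-O-triethylsilyl ether F4. Esterification of the remaining 3-hydroxyl with 25 (EDC, DMAP) would give the 3-O-[(2R)-2-methylbutanoyl] ester F5. Selective removal of the triethylsilyl group (PPTS, MeOH, 0 °C) would give the 4-hydroxy ester F6. Angeloylation of its only free hydroxyl with 23 (LiHMDS, THF, −78 °C) rejoins the route at 26. Should the 3-hydroxyl prove the more reactive one, the two acylations of the main route are simply run in reverse order.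

**Further compounds**
F1 | step 13 | (1R,5R,7R)-7-[(1Z,3R)-3-[(tert-butyldimethylsilyl)oxy]-4-chloro-4-methylpent-1-en-1-yl]-4,7-dimethylbicyclo[3.1.1]hept-3-ene-2,6-dione | O=C1[C@H]2C(=O)C=C(C)[C@@H]1[C@@]2(C)/C=C\[C@@H](O[Si](C)(C)C(C)(C)C)C(C)(C)Cl
F2 | step 13 | 6-[(2-phenylaziridin-1-yl)imino] derivative of F1 (N-aziridinylimine) | c1ccc(cc1)C3CN3N=C1[C@H]2C(=O)C=C(C)[C@@H]1[C@@]2(C)/C=C\[C@@H](O[Si](C)(C)C(C)(C)C)C(C)(C)Cl
F3 | step 8 | (2E,5S,6E,10S)-10-[(tert-butyldimethylsilyl)oxy]-3,7,11-trimethyl-1-(pyrrolidin-1-yl)-5-[(triethylsilyl)oxy]dodeca-2,6,11-trien-8-yn-1-one | O=C(N1CCCC1)/C=C(\C)C[C@H](O[Si](CC)(CC)CC)/C=C(\C)C#C[C@@H](O[Si](C)(C)C(C)(C)C)C(C)=C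
F4 | step 15 | 5-[(tert-butyldimethylsilyl)oxy]-3-hydroxy-2,6,6,11-tetramethyl-4-[(triethylsilyl)oxy]tricyclo[5.4.0.0^2,8]undec-10-en-9-one (configuration as in 22) | CC[Si](CC)(CC)O[C@@H]1[C@@H](O[Si](C)(C)C(C)(C)C)C(C)(C)[C@@H]2[C@H]3C(=O)C=C(C)[C@@H]2[C@@]3(C)[C@@H]1O
F5 | step 15 | 5-[(tert-butyldimethylsilyl)oxy]-2,6,6,11-tetramethyl-9-oxo-4-[(triethylsilyl)oxy]tricyclo[5.4.0.0^2,8]undec-10-en-3-yl (2R)-2-methylbutanoate (configuration as in 22) | CC[Si](CC)(CC)O[C@@H]1[C@@H](O[Si](C)(C)C(C)(C)C)C(C)(C)[C@@H]2[C@H]3C(=O)C=C(C)[C@@H]2[C@@]3(C)[C@@H]1OC(=O)[C@H](C)CC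
F6 | step 15 | 5-[(tert-butyldimethylsilyl)oxy]-4-hydroxy-2,6,6,11-tetramethyl-9-oxotricyclo[5.4.0.0^2,8]undec-10-en-3-yl (2R)-2-methylbutanoate (configuration as in 22) | O[C@@H]1[C@@H](O[Si](C)(C)C(C)(C)C)C(C)(C)[C@@H]2[C@H]3C(=O)C=C(C)[C@@H]2[C@@]3(C)[C@@H]1OC(=O)[C@H](C)CC
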